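**Plan**

- **Feature.** Ring A is labelled a1 (aroyl), a2 (OH), a3 (H), a4 (CH3), a5 (OMe), a6 (bonded to indenone C2). It has a para-dioxygenated four-carbon edge a2–a3–a4–a5. Opposite lies a two-carbon edge a1–a6 that carries a ketone and a vinyl carbon. This is the imprint of a 1,1,4-trioxygenated butadiene on an ynone.
- **Cuts.** First the O–isopropyl bond at C4, then a5–a6 and a2–a1 of ring A, then the alkyne–C2 bond. After that the C2–Br bond with the C2=C3 unsaturation, and finally C1–C7a and C3–C3a of the five-membered ring. Indenone locants: C1 carbonyl, C2, C3, C3a, C4 to C7 in ring B, C7a.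
- **Forward, part 1.** Ring B is bought as a phenol and brominated at the future C3a. Its Grignard reagent is joined to the benzylidene Meldrum's acid of 2,6-dimethoxybenzaldehyde (C3a–C3). Friedel–Crafts acylation closes the five-membered ring (C1–C7a). Enolate dibromination and loss of HBr give the 2-bromoindenone.
- **Forward, part 2.** Sonogashira coupling and oxidation attach the aroyl alkyne. Ring A is built last by Diels–Alder addition and aromatisation, and BCl3 frees the C4 phenol.
- **Stereochemistry.** The target has no stereocentre, and the racemic sp3 centres made on the way (C3, the carbinol carbon, a5) are all flattened again. Only one geometry must be controlled: the Z-enoate that steers γ-deprotonation to CH2OMe in the diene synthesis. It comes from a syn-carbocupration.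

Key step: step 14

Remark: the target SMILES holds no stereodescriptor, so hindered rotation about the aryl–carbon bonds is not treated as a stereochemical element and all sp3 intermediates are racemic.

**Route**

Step 1
Reactants: 1 4-methoxy-3-methylphenol
Product: 2 4-isopropoxy-1-methoxy-2-methylbenzene
Conditions: 2-bromopropane, K2CO3, DMF, 60 °C
Reagents that add atoms: 2-bromopropane, CC(C)Br
Why: Williamson ether synthesis at the only acidic site; the secondary alkyl aryl ether withstands magnesium, lithium amides, palladium catalysis and catalytic Sc(OTf)3 and can be removed at the end in the presence of methyl ethers.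

Step 2
Reactants: 2 4-isopropoxy-1-methoxy-2-methylbenzene
Product: 3 1-bromo-2-isopropoxy-5-methoxy-4-methylbenzene
Conditions: NBS, MeCN, 0 °C to rt, dark
Reagents that add atoms: N-bromosuccinimide, O=C1CCC(=O)N1Br
Why: Electrophilic aromatic bromination of a 2,5-dialkoxytoluene goes para to the methyl group and ortho to the alkoxy group, which marks the most nucleophilic ring B carbon, the future C3a, for the bond to C3.

Step 3
Reactants: 4 2,6-dimethoxybenzaldehyde; 5 Meldrum's acid (2,2-dimethyl-1,3-dioxane-4,6-dione)
Product: 6 5-(2,6-dimethoxybenzylidene)-2,2-dimethyl-1,3-dioxane-4,6-dione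
Conditions: piperidine (cat.), AcOH (cat.), toluene, molecular sieves 4 Å, rt to 50 °C
Reagents that add atoms: none
Why: Knoevenagel condensation of a non-enolisable aldehyde with the very acidic methylene of 5, driven by removal of water.

Step 4
Reactants: 3 1-bromo-2-isopropoxy-5-methoxy-4-methylbenzene; 6 5-(2,6-dimethoxybenzylidene)-2,2-dimethyl-1,3-dioxane-4,6-dione
Product: 8 5-[(2,6-dimethoxyphenyl)(2-isopropoxy-5-methoxy-4-methylphenyl)methyl]-2,2-dimethyl-1,3-dioxane-4,6-dione (racemic), via arylmagnesium bromide 7 (not isolated)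
Conditions: 3, Mg turnings, I2 (cat.), THF, reflux; then 6, THF, −20 °C to rt; 1 M HCl work-up
Reagents that add atoms: none
Why: Grignard formation followed by conjugate addition to an arylidene Meldrum's acid, a very strong Michael acceptor that offers no 1,2-pathway, forms C3a–C3 with fixed regiochemistry on ring B; the new stereocentre C3 is racemic and is flattened in step 6.

Step 5
Reactants: 8 5-[(2,6-dimethoxyphenyl)(2-isopropoxy-5-methoxy-4-methylphenyl)methyl]-2,2-dimethyl-1,3-dioxane-4,6-dione
Product: 10 3-(2,6-dimethoxyphenyl)-4-isopropoxy-7-methoxy-6-methylindan-1-one (racemic), via indanone-2-carboxylic acid 9 (not isolated)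
Conditions: Sc(OTf)3 (10 mol %), MeNO2, 100 °C
Reagents that add atoms: none
Why: Intramolecular Friedel–Crafts acylation of a benzyl Meldrum's acid under Sc(OTf)3 catalysis closes the five-membered ring at C7a, the only free ortho position of either aryl group (C4 carries OiPr, the dimethoxyphenyl ring carries OMe at both ortho carbons), and the β-keto acid 9 left after loss of acetone decarboxylates at this temperature.

Step 6
Reactants: 10 3-(2,6-dimethoxyphenyl)-4-isopropoxy-7-methoxy-6-methylindan-1-one
Product: 13 2-bromo-3-(2,6-dimethoxyphenyl)-4-isopropoxy-7-methoxy-6-methylinden-1-one, via 2-bromoindanone 11 (not isolated), via 2,2-dibromoindanone 12 (not isolated)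
Conditions: LiN(SiMe3)2 (1.1 equiv), THF, −78 °C, then NBS (1.05 equiv); the same two additions repeated; then DBU (2 equiv), −78 °C to rt; 1 M HCl work-up
Reagents that add atoms: N-bromosuccinimide, O=C1CCC(=O)N1Br
Why: Two enolate α-brominations followed by E2 dehydrobromination across C2–C3: a lithium enolate takes bromine from NBS at −78 °C far faster than the resorcinol-type dimethoxyphenyl ring can react, which is why the halogen enters at the indanone level instead of by electrophilic bromination of an indenone, and the C3 stereocentre disappears.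

Step 7
Reactants: 4 2,6-dimethoxybenzaldehyde; 14 ethynylmagnesium bromide (commercial solution in THF)
Product: 15 1-(2,6-dimethoxyphenyl)prop-2-yn-1-ol (racemic)
Conditions: THF, 0 °C; then H2O
Reagents that add atoms: none
Why: 1,2-Addition of an alkynyl Grignard reagent to a non-enolisable aldehyde; the carbinol stereocentre is racemic and is removed in step 9.

Step 8
Reactants: 13 2-bromo-3-(2,6-dimethoxyphenyl)-4-isopropoxy-7-methoxy-6-methylinden-1-one; 15 1-(2,6-dimethoxyphenyl)prop-2-yn-1-ol
Product: 16 3-(2,6-dimethoxyphenyl)-2-[3-(2,6-dimethoxyphenyl)-3-hydroxyprop-1-ynyl]-4-isopropoxy-7-methoxy-6-methylinden-1-one (racemic)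
Conditions: PdCl2(PPh3)2 (5 mol %), CuI (10 mol %), Et3N, THF, degassed, rt to 40 °C
Reagents that add atoms: none
Why: Sonogashira coupling: the C–Br bond of an α-bromoenone adds readily to zerovalent palladium, no electrophilic reagent touches the electron-rich rings, and the low temperature holds back base-induced isomerisation of the propargylic alcohol to an enone.

Step 9
Reactants: 16 3-(2,6-dimethoxyphenyl)-2-[3-(2,6-dimethoxyphenyl)-3-hydroxyprop-1-ynyl]-4-isopropoxy-7-methoxy-6-methylinden-1-one
Product: 17 2-[3-(2,6-dimethoxyphenyl)-3-oxoprop-1-ynyl]-3-(2,6-dimethoxyphenyl)-4-isopropoxy-7-methoxy-6-methylinden-1-one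
Conditions: MnO2 (activated, excess), CH2Cl2, rt
Reagents that add atoms: none
Why: MnO2 oxidation of an alcohol that is both propargylic and benzylic, under neutral conditions that avoid ionisation of the acid-labile carbinol.

Step 10
Reactants: 18 3-methoxyprop-1-yne
Product: 20 methyl 4-methoxybut-2-ynoate, via lithium acetylide 19 (not isolated)
Conditions: n-BuLi, THF, −78 °C; then ClCO2Me, −78 to 0 °C
Reagents that add atoms: methyl chloroformate, COC(=O)Cl
Why: Deprotonation of a terminal alkyne and C-acylation of the lithium acetylide with a chloroformate.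

Step 11
Reactants: 20 methyl 4-methoxybut-2-ynoate
Product: 21 methyl (Z)-4-methoxy-3-methylbut-2-enoate
Conditions: Me2CuLi (from MeLi and CuI), THF, −78 °C; AcOH in THF added at −78 °C
Reagents that add atoms: lithium dimethylcuprate Me2CuLi, [Li+].C[Cu-]C (made in the flask from methyllithium, [Li]C, and CuI)
Why: Syn-carbocupration (conjugate addition of a lithium dialkylcuprate to an alkynoate) with protonation at −78 °C places the new methyl group and the incoming hydrogen cis, so CH2OMe ends cis to the ester (Z), the way precursors of β-substituted butenolides are commonly made.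

Step 12
Reactants: 21 methyl (Z)-4-methoxy-3-methylbut-2-enoate
Product: 22 (Z)-4-methoxy-3-methylbut-2-enoic acid
Conditions: LiOH, THF/H2O, rt; then 1 M HCl to pH 3 at 0 °C
Reagents that add atoms: lithium hydroxide, [Li+].[OH-]
Why: Saponification of a methyl ester; neither the Z-alkene nor the allylic methyl ether is affected by LiOH at rt, and cold acidification avoids lactonisation.

Step 13
Reactants: 22 (Z)-4-methoxy-3-methylbut-2-enoic acid
Product: 24 (E)-4-methoxy-3-methyl-1,1-bis(trimethylsilyloxy)buta-1,3-diene, via dilithium dienediolate 23 (not isolated)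
Conditions: LiN(iPr)2 (2.2 equiv), THF, −78 to 0 °C; Me3SiCl (2.5 equiv), −78 °C to rt; filtration in pentane under Ar, bulb-to-bulb distillation
Reagents that add atoms: chlorotrimethylsilane, C[Si](C)(C)Cl
Why: Double deprotonation of an α,β-unsaturated acid and O-silylation of the dienediolate (bis-silyl ketene acetal formation): the lithium amide held by the carboxylate removes a proton from the γ-carbon cis to it, here CH2OMe and not CH3, and allylic strain turns OMe away from the carboxylate so that the enol ether should form as the E isomer.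

Step 14
Reactants: 17 2-[3-(2,6-dimethoxyphenyl)-3-oxoprop-1-ynyl]-3-(2,6-dimethoxyphenyl)-4-isopropoxy-7-methoxy-6-methylinden-1-one; 24 (E)-4-methoxy-3-methyl-1,1-bis(trimethylsilyloxy)buta-1,3-diene
Product: 26 acredinone A C4 isopropyl ether, via cyclohexadiene adduct 25 (not isolated)
Conditions: 24 (3 equiv), toluene, 80 °C, sealed tube, Ar; then 1 M HCl, THF, rt
Reagents that add atoms: none
Why: The two silyloxy groups on a2 make the far diene terminus a5 the nucleophilic end, so a5 bonds to a6, the β-carbon of the ynone, and a2 bonds to a1 next to the ketone in a concerted but highly asynchronous [4+2] cycloaddition whose stepwise limit is a vinylogous Mukaiyama–Michael addition followed by closure of the allenolate onto a2. Ring A closes as the six-membered cyclohexa-1,4-diene 25 in this cycloaddition mode, both new σ-bonds (a5–a6 and a2–a1) being formed in the same operation. Aqueous acid then ionises the bis-silyl ketal at a2, the a5 hydrogen is lost and the remaining silyl ether is hydrolysed, which leaves OH on a2 and OMe on a5; loss of methanol is no competing route to an arene because a2 carries no hydrogen. The closest known reaction type is the Diels–Alder addition and aromatisation of vinylketene silyl acetals with acetylenic ketones to give phenols, the a5 methoxy group being one more donor on that diene class. The only stereocentre formed, a5 in 25, is racemic and vanishes on aromatisation. The step needs a5-to-a6 regioselectivity, secured by two oxygen donors on a2 outweighing one on a5 and by the aroyl group being the only acceptor in conjugation with the alkyne (C2 is the α-carbon of the indenone), and it needs the alkyne to react in preference to the indenone C2=C3 bond, which is tetrasubstituted and shielded by the dimethoxyphenyl ring.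

Step 15
Reactants: 26 acredinone A C4 isopropyl ether
Product: 27 acredinone A
Conditions: BCl3 (4 equiv), CH2Cl2, −78 to −20 °C; then H2O
Reagents that add atoms: none
Why: Lewis-acid dealkylation: BCl3 cleaves an isopropyl aryl ether through a secondary-cation-like transition state at temperatures at which methyl ethers, which need chloride attack at CH3, stay intact, and the boron aryloxides are hydrolysed on work-up.

**Compound list**

1 | 4-methoxy-3-methylphenol | COc1ccc(O)cc1C | starting material
2 | 4-isopropoxy-1-methoxy-2-methylbenzene | COc1ccc(OC(C)C)cc1C | intermediate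
3 | 1-bromo-2-isopropoxy-5-methoxy-4-methylbenzene | COc1cc(Br)c(OC(C)C)cc1C | intermediate
4 | 2,6-dimethoxybenzaldehyde | COc1cccc(OC)c1C=O | starting material
5 | Meldrum's acid (2,2-dimethyl-1,3-dioxane-4,6-dione) | CC1(C)OC(=O)CC(=O)O1 | starting material
6 | 5-(2,6-dimethoxybenzylidene)-2,2-dimethyl-1,3-dioxane-4,6-dione | COc1cccc(OC)c1C=C1C(=O)OC(C)(C)OC1=O | intermediate
7 | (2-isopropoxy-5-methoxy-4-methylphenyl)magnesium bromide (formed in the flask) | COc1cc([Mg]Br)c(OC(C)C)cc1C | intermediate
8 | 5-[(2,6-dimethoxyphenyl)(2-isopropoxy-5-methoxy-4-methylphenyl)methyl]-2,2-dimethyl-1,3-dioxane-4,6-dione (racemic) | COc1cccc(OC)c1C(c1cc(OC)c(C)cc1OC(C)C)C1C(=O)OC(C)(C)OC1=O | intermediate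
9 | 3-(2,6-dimethoxyphenyl)-4-isopropoxy-7-methoxy-6-methyl-1-oxoindane-2-carboxylic acid (racemic, formed in the flask) | O=C1C(C(=O)O)C(c2c(OC)cccc2OC)c2c(OC(C)C)cc(C)c(OC)c21 | intermediate
10 | 3-(2,6-dimethoxyphenyl)-4-isopropoxy-7-methoxy-6-methylindan-1-one (racemic) | O=C1CC(c2c(OC)cccc2OC)c2c(OC(C)C)cc(C)c(OC)c21 | intermediate
11 | 2-bromo-3-(2,6-dimethoxyphenyl)-4-isopropoxy-7-methoxy-6-methylindan-1-one (racemic, relative configuration of no consequence, formed in the flask) | O=C1C(Br)C(c2c(OC)cccc2OC)c2c(OC(C)C)cc(C)c(OC)c21 | intermediate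
12 | 2,2-dibromo-3-(2,6-dimethoxyphenyl)-4-isopropoxy-7-methoxy-6-methylindan-1-one (racemic, formed in the flask) | O=C1C(Br)(Br)C(c2c(OC)cccc2OC)c2c(OC(C)C)cc(C)c(OC)c21 | intermediate
13 | 2-bromo-3-(2,6-dimethoxyphenyl)-4-isopropoxy-7-methoxy-6-methylinden-1-one | O=C1C(Br)=C(c2c(OC)cccc2OC)c2c(OC(C)C)cc(C)c(OC)c21 | intermediate
14 | ethynylmagnesium bromide | C#C[Mg]Br | starting material
15 | 1-(2,6-dimethoxyphenyl)prop-2-yn-1-ol (racemic) | C#CC(O)c1c(OC)cccc1OC | intermediate
16 | 3-(2,6-dimethoxyphenyl)-2-[3-(2,6-dimethoxyphenyl)-3-hydroxyprop-1-ynyl]-4-isopropoxy-7-methoxy-6-methylinden-1-one (racemic) | O=C1C(C#CC(O)c2c(OC)cccc2OC)=C(c2c(OC)cccc2OC)c2c(OC(C)C)cc(C)c(OC)c21 | intermediate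
17 | 2-[3-(2,6-dimethoxyphenyl)-3-oxoprop-1-ynyl]-3-(2,6-dimethoxyphenyl)-4-isopropoxy-7-methoxy-6-methylinden-1-one | O=C1C(C#CC(=O)c2c(OC)cccc2OC)=C(c2c(OC)cccc2OC)c2c(OC(C)C)cc(C)c(OC)c21 | intermediate
18 | 3-methoxyprop-1-yne | C#CCOC | starting material
19 | lithium 3-methoxyprop-1-yn-1-ide (formed in the flask) | [Li]C#CCOC | intermediate
20 | methyl 4-methoxybut-2-ynoate | COCC#CC(=O)OC | intermediate
21 | methyl (Z)-4-methoxy-3-methylbut-2-enoate | COC/C(C)=C\C(=O)OC | intermediate
22 | (Z)-4-methoxy-3-methylbut-2-enoic acid | COC/C(C)=C\C(=O)O | intermediate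
23 | dilithium (E)-4-methoxy-3-methylbuta-1,3-diene-1,1-diolate (formed in the flask) | [Li+].[Li+].[O-]C([O-])=C/C(C)=C/OC | intermediate
24 | (E)-4-methoxy-3-methyl-1,1-bis(trimethylsilyloxy)buta-1,3-diene | C[Si](C)(C)OC(O[Si](C)(C)C)=C/C(C)=C/OC | intermediate
25 | cyclohexa-1,4-diene adduct: a2 bears two OSiMe3, a3=a4, a5 bears H and OMe, a1=a6 (racemic at a5, formed in the flask) | COC1C(C)=CC(O[Si](C)(C)C)(O[Si](C)(C)C)C(C(=O)c2c(OC)cccc2OC)=C1C1=C(c2c(OC)cccc2OC)c2c(OC(C)C)cc(C)c(OC)c2C1=O | intermediate
26 | acredinone A C4 isopropyl ether | O=C1C(c2c(OC)c(C)cc(O)c2C(=O)c2c(OC)cccc2OC)=C(c2c(OC)cccc2OC)c2c(OC(C)C)cc(C)c(OC)c21 | intermediate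
27 | acredinone A | COc1cccc(OC)c1C(=O)c1c(O)cc(C)c(OC)c1C1=C(c2c(OC)cccc2OC)c2c(O)cc(C)c(OC)c2C1=O | target

**Step count**

Total step count: 15 steps.
Longest linear sequence: 9 steps (steps 1, 2, 4, 5, 6, 8, 9, 14, 15).

**Steps most likely to fail**

1. **Step 14.** The crowded alkyne may take up the diene more slowly than the acyclic bis-silyl ketene acetal is lost through silyl migration, hydrolysis or oligomerisation. The diene may also populate its s-cis form too little.

 Fallback, from 17 back to 26: the two diene oxygens are tied together in a furan. Commercial 4-methylfuran-2(5H)-one is silylated (tBuMe2SiOTf, Et3N, CH2Cl2, 0 °C) to 2-(tert-butyldimethylsilyloxy)-4-methylfuran F1. This diene is locked s-cis, and its nucleophilic C5 corresponds to a5. Heating F1 with 17 in toluene should give the oxa-bridged cycloadduct F2. F2 opens at its ketal bridgehead a2 and loses the a5 hydrogen to give the ring A hydroquinone monosilyl ether F3 (a5 OH, a2 OSi). Methylation of the free a5 phenol (MeI, K2CO3, acetone) gives the a5 methyl ether F4. Bu4NF buffered with AcOH in THF then removes the silyl group and delivers 26.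

2. **Step 6.** HBr may be lost prematurely after the first bromination. The electron-rich dimethoxyphenyl ring may also be brominated if enolate formation is incomplete.

 Fallback, from 10 back to 16: an oxygen handle replaces the halogen, so no brominating agent is used at all. The potassium enolate of 10 (KN(SiMe3)2, THF, −78 °C) is hydroxylated with 2-(phenylsulfonyl)-3-phenyloxaziridine to the 2-hydroxyindanone F5. Dess–Martin oxidation gives the 1,2-dione, which rests as its enol, the 2-hydroxyindenone F6. Tf2O with 2,6-lutidine in CH2Cl2 at −78 °C gives the 2-indenonyl triflate F7. Sonogashira coupling of F7 with 15 under the conditions of step 8 gives 16.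

3. **Step 5.** The Lewis acid may break the doubly benzylic bond between C3 and the Meldrum's acid carbon (a retro-Michael type fragmentation). This could be faster than acylation at the only moderately activated C7a.

 Fallback, from 8 back to 10: the carbon leaving group is removed first. Heating 8 in pyridine/H2O hydrolyses and decarboxylates it to 3-(2,6-dimethoxyphenyl)-3-(2-isopropoxy-5-methoxy-4-methylphenyl)propanoic acid F8. F8 is cyclised through its mixed anhydride ((CF3CO)2O, CH2Cl2, 0 °C to rt) in a classical intramolecular Friedel–Crafts acylation to 10.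

**Further compounds**

F1 | step 14 | 2-(tert-butyldimethylsilyloxy)-4-methylfuran | Cc1coc(O[Si](C)(C)C(C)(C)C)c1
F2 | step 14 | oxa-bridged cycloadduct (7-oxabicyclo[2.2.1]hepta-2,5-diene, bridgeheads a2 with OSi and a5 with H, racemic) | CC1=CC2(O[Si](C)(C)C(C)(C)C)OC1C(C1=C(c3c(OC)cccc3OC)c3c(OC(C)C)cc(C)c(OC)c3C1=O)=C2C(=O)c1c(OC)cccc1OC
F3 | step 14 | ring A hydroquinone monosilyl ether (a5 OH, a2 OSitBuMe2, C4 OiPr) | O=C1C(c2c(O)c(C)cc(O[Si](C)(C)C(C)(C)C)c2C(=O)c2c(OC)cccc2OC)=C(c2c(OC)cccc2OC)c2c(OC(C)C)cc(C)c(OC)c21
F4 | step 14 | a5 methyl ether (a5 OMe, a2 OSitBuMe2, C4 OiPr) | O=C1C(c2c(OC)c(C)cc(O[Si](C)(C)C(C)(C)C)c2C(=O)c2c(OC)cccc2OC)=C(c2c(OC)cccc2OC)c2c(OC(C)C)cc(C)c(OC)c21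
F5 | step 6 | 3-(2,6-dimethoxyphenyl)-2-hydroxy-4-isopropoxy-7-methoxy-6-methylindan-1-one (racemic) | O=C1C(O)C(c2c(OC)cccc2OC)c2c(OC(C)C)cc(C)c(OC)c21
F6 | step 6 | 3-(2,6-dimethoxyphenyl)-2-hydroxy-4-isopropoxy-7-methoxy-6-methylinden-1-one | O=C1C(O)=C(c2c(OC)cccc2OC)c2c(OC(C)C)cc(C)c(OC)c21
F7 | step 6 | 3-(2,6-dimethoxyphenyl)-4-isopropoxy-7-methoxy-6-methyl-1-oxoinden-2-yl trifluoromethanesulfonate | O=C1C(OS(=O)(=O)C(F)(F)F)=C(c2c(OC)cccc2OC)c2c(OC(C)C)cc(C)c(OC)c21
F8 | step 5 | 3-(2,6-dimethoxyphenyl)-3-(2-isopropoxy-5-methoxy-4-methylphenyl)propanoic acid (racemic) | COc1cccc(OC)c1C(CC(=O)O)c1cc(OC)c(C)cc1OC(C)C
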